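The target is cut at O1–C8a, C4a–C4 and O1–C2 in both halves, which exposes the C4–C3–C3''–C4'' succinyl core flanked by two phloroglucinol-type rings A. One fluoride-triggered operation inserts two 3,5-dioxygenated benzynes into the two carboxylic C–O bonds of a (2E,3E)-2,3-bis(arylidene)succinic acid and closes both rings C by oxa-Michael addition, setting all four stereocentres. The diacid is unsymmetrical from the start, 4-methoxybenzylidene on one side and 4-(4-methoxybenzyloxy)benzylidene on the other, so the rings B never have to be told apart later and no alkene-bearing protecting group meets the aryne. One hydrogenolysis and a resolution finish the synthesis.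

Key step: step 6

Remark: 5 and 8 are taken as catalogue compounds; nothing in the cascade is enantioselective, so the absolute configuration comes from a final resolution, and racemates are written with the SMILES of the enantiomer that is carried on.

Step 1
Reactants: 1 diethyl succinate; 2 4-methoxybenzaldehyde
Product: 3 (E)-3-(ethoxycarbonyl)-4-(4-methoxyphenyl)but-3-enoic acid
Conditions: KOtBu, tBuOH, reflux; then 1 M HCl
Reagents that add atoms: none
Why: Stobbe condensation, in which the succinate enolate adds to the aldehyde, the alkoxide lactonises onto the second ester and E1cB opening of the paraconic ester gives the (E)-arylidene half-ester with the aryl group trans to the conjugated ester.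

Step 2
Reactants: 3 (E)-3-(ethoxycarbonyl)-4-(4-methoxyphenyl)but-3-enoic acid
Product: 4 diethyl (E)-2-(4-methoxybenzylidene)succinate
Conditions: EtOH, H2SO4 (cat.), reflux
Reagents that add atoms: ethanol, CCO
Why: Fischer esterification of the unconjugated acid restores the diester that a second Stobbe condensation needs and leaves the (E)-alkene alone.

Step 3
Reactants: 4 diethyl (E)-2-(4-methoxybenzylidene)succinate; 5 4-[(4-methoxybenzyl)oxy]benzaldehyde
Product: 7 (2E,3E)-2-(4-methoxybenzylidene)-3-{4-[(4-methoxybenzyl)oxy]benzylidene}succinic acid, via half-ester 6 (not isolated)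
Conditions: NaOEt, EtOH, reflux; then aq NaOH, reflux; cold 1 M HCl to pH 3; light excluded
Reagents that add atoms: sodium hydroxide (supplies one carboxyl oxygen), [Na+].[OH-]
Why: A second Stobbe condensation at the remaining methylene group gives the (E,E)-diene half-ester 6, which hydroxide saponifies in the same flask, and the 4-methoxybenzyl ether is stable to base and to brief cold acidification.

Step 4
Reactants: 8 3,5-bis(benzyloxy)phenol
Product: 9 2-bromo-3,5-bis(benzyloxy)phenol
Conditions: NBS (1.0 equiv), CH2Cl2, −78 °C to 0 °C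
Reagents that add atoms: N-bromosuccinimide, O=C1CCC(=O)N1Br
Why: Electrophilic aromatic bromination goes to C2, ortho to the hydroxyl group and para to a benzyloxy group, because C4 between two benzyloxy groups is more hindered and one equivalent at low temperature holds back dibromination.

Step 5
Reactants: 9 2-bromo-3,5-bis(benzyloxy)phenol
Product: 12 3,5-bis(benzyloxy)-2-(trimethylsilyl)phenyl trifluoromethanesulfonate, via aryl silyl ether 10 (not isolated), via lithium phenoxide 11 (not isolated)
Conditions: HMDS, THF, reflux, then concentrate; n-BuLi, THF, −100 °C to −78 °C; Tf2O, −100 °C to rt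
Reagents that add atoms: hexamethyldisilazane, C[Si](C)(C)N[Si](C)(C)C; trifluoromethanesulfonic anhydride, O=S(=O)(OS(=O)(=O)C(F)(F)F)C(F)(F)F
Why: O-silylation, bromine–lithium exchange and 1,3-migration of silicon from oxygen to carbon (retro-Brook rearrangement) put the silyl group on C2, and the lithium phenoxide is triflated in the same flask, which is the standard entry to ortho-silylaryl triflates.

Step 6
Reactants: 7 (2E,3E)-2-(4-methoxybenzylidene)-3-{4-[(4-methoxybenzyl)oxy]benzylidene}succinic acid; 12 3,5-bis(benzyloxy)-2-(trimethylsilyl)phenyl trifluoromethanesulfonate (2 equiv consumed, 3 equiv used)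
Product: 15 racemic (2S*,3R*,2''R*,3''S*)-5,7,5'',7''-tetrakis(benzyloxy)-4'-methoxy-4'''-(4-methoxybenzyloxy)-3,3''-biflavanone, via 3,5-bis(benzyloxy)benzyne 13 (not isolated), via bis(2-hydroxyaryl) dione 14 (not isolated)
Conditions: CsF (8 equiv), THF, 125 °C, sealed tube, light excluded; then chromatography on silica
Reagents that add atoms: none
Why: Proposed new method: CsF releases aryne 13 from 12, each carboxylate of 7 adds through oxygen to the aryne carbon remote from the flanking benzyloxy group (O1–C8a, O1''–C8a''), and the aryl anion left beside that benzyloxy group attacks the adjacent ester carbonyl through a four-membered alkoxide that opens to an ortho-acyl phenoxide (C4a–C4, C4a''–C4''), so that the bis-phenoxide of 14 results. The closest known reaction type is the CsF-mediated insertion of an aryne into the C–O bond of a single alpha,beta-unsaturated carboxylic acid with ring closure in the same flask to a 4-chromanone, which has not been shown twice on one 2,3-bis(arylidene)succinic acid. Each ring C then closes by 6-endo-trig oxa-Michael addition of the phenoxide to its arylidene carbon (O1–C2, O1''–C2''), and the enolate is protonated at C3 or C3'' by the hydrogen fluoride that the carboxylic acid left behind. C2 against C3 and C2'' against C3'' should end trans under thermodynamic control, since the closure is reversible and C3–H is enolisable in the basic fluoride medium, whereas nothing in 7 fixes one ring C against the other, so that the C2-symmetric trans,trans diastereomer is expected beside 15, to be separated on silica and returned to the equilibrium with DBU. The selectivity that the step must have is the orientation of the aryne (5,7- and not 6,8-dioxygenation), and the inductive pull of the benzyloxy group next to the triple bond secures it by placing the carbanion ortho to that oxygen; the alkene geometry of 7 is lost in the closure and 15 is necessarily racemic.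

Step 7
Reactants: 15 racemic (2S*,3R*,2''R*,3''S*)-5,7,5'',7''-tetrakis(benzyloxy)-4'-methoxy-4'''-(4-methoxybenzyloxy)-3,3''-biflavanone
Product: 16 racemic (2S*,3R*,2''R*,3''S*)-5,7,5'',7'',4'''-pentahydroxy-4'-methoxy-3,3''-biflavanone
Conditions: H2 (1 atm), 10% Pd/C, EtOAc/MeOH, rt
Reagents that add atoms: none
Why: Catalytic hydrogenolysis cleaves the four benzyl aryl ethers and the 4-methoxybenzyl aryl ether under neutral conditions that leave the methyl ether, the C4 ketones and the base-labile C2 and C3 centres untouched.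

Step 8
Reactants: 16 racemic (2S*,3R*,2''R*,3''S*)-5,7,5'',7'',4'''-pentahydroxy-4'-methoxy-3,3''-biflavanone
Product: 17 (2S,3R,2''R,3''S)-5,7,5'',7'',4'''-pentahydroxy-4'-methoxy-3,3''-biflavanone
Conditions: preparative SFC, amylose tris(3,5-dimethylphenylcarbamate) on silica, CO2/MeOH
Reagents that add atoms: none
Why: Resolution on a chiral stationary phase should succeed because the two enantiomers present their 4-hydroxyphenyl flavanone half in opposite configuration, the situation in which polysaccharide carbamate phases separate the enantiomers of simple 5,7-dihydroxyflavanones, and the wanted fraction is to be assigned by X-ray analysis of a heavy-atom derivative or by comparison with natural material.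

Compound list
1 | diethyl succinate | CCOC(=O)CCC(=O)OCC | starting material
2 | 4-methoxybenzaldehyde | COc1ccc(C=O)cc1 | starting material
3 | (E)-3-(ethoxycarbonyl)-4-(4-methoxyphenyl)but-3-enoic acid | CCOC(=O)/C(CC(=O)O)=C/c1ccc(OC)cc1 | intermediate
4 | diethyl (E)-2-(4-methoxybenzylidene)succinate | CCOC(=O)/C(CC(=O)OCC)=C/c1ccc(OC)cc1 | intermediate
5 | 4-[(4-methoxybenzyl)oxy]benzaldehyde | COc1ccc(COc2ccc(C=O)cc2)cc1 | starting material
6 | (2E,3E)-3-(ethoxycarbonyl)-2-(4-methoxybenzylidene)-4-{4-[(4-methoxybenzyl)oxy]phenyl}but-3-enoic acid (free acid on the 4-methoxybenzylidene carbon, ethyl ester on the other) | COc1ccc(/C=C(C(=O)O)\C(=C/c2ccc(OCc3ccc(OC)cc3)cc2)C(=O)OCC)cc1 | intermediate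
7 | (2E,3E)-2-(4-methoxybenzylidene)-3-{4-[(4-methoxybenzyl)oxy]benzylidene}succinic acid | COc1ccc(/C=C(C(=O)O)\C(=C/c2ccc(OCc3ccc(OC)cc3)cc2)C(=O)O)cc1 | intermediate
8 | 3,5-bis(benzyloxy)phenol | Oc1cc(OCc2ccccc2)cc(OCc2ccccc2)c1 | starting material
9 | 2-bromo-3,5-bis(benzyloxy)phenol | Oc1cc(OCc2ccccc2)cc(OCc2ccccc2)c1Br | intermediate
10 | [3,5-bis(benzyloxy)-2-bromophenoxy]trimethylsilane | C[Si](C)(C)Oc1cc(OCc2ccccc2)cc(OCc2ccccc2)c1Br | intermediate
11 | lithium 3,5-bis(benzyloxy)-2-(trimethylsilyl)phenoxide | [Li+].[O-]c1cc(OCc2ccccc2)cc(OCc2ccccc2)c1[Si](C)(C)C | intermediate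
12 | 3,5-bis(benzyloxy)-2-(trimethylsilyl)phenyl trifluoromethanesulfonate | C[Si](C)(C)c1c(OS(=O)(=O)C(F)(F)F)cc(OCc2ccccc2)cc1OCc1ccccc1 | intermediate
13 | 3,5-bis(benzyloxy)benzyne (triple bond between C1 and C2, benzyloxy groups on C3 and C5) | C1#CC(OCc2ccccc2)=CC(OCc2ccccc2)=C1 | intermediate
14 | (2E,3E)-1,4-bis[2,4-bis(benzyloxy)-6-hydroxyphenyl]-2-(4-methoxybenzylidene)-3-{4-[(4-methoxybenzyl)oxy]benzylidene}butane-1,4-dione (present as its bis-phenoxide) | COc1ccc(/C=C(C(=O)c2c(O)cc(OCc3ccccc3)cc2OCc2ccccc2)\C(=C/c2ccc(OCc3ccc(OC)cc3)cc2)C(=O)c2c(O)cc(OCc3ccccc3)cc2OCc2ccccc2)cc1 | intermediate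
15 | racemic (2S*,3R*,2''R*,3''S*)-5,7,5'',7''-tetrakis(benzyloxy)-4'-methoxy-4'''-(4-methoxybenzyloxy)-3,3''-biflavanone (both rings C trans) | COc1ccc([C@H]2Oc3cc(OCc4ccccc4)cc(OCc4ccccc4)c3C(=O)[C@@H]2[C@@H]2C(=O)c3c(OCc4ccccc4)cc(OCc4ccccc4)cc3O[C@H]2c2ccc(OCc3ccc(OC)cc3)cc2)cc1 | intermediate
16 | racemic (2S*,3R*,2''R*,3''S*)-5,7,5'',7'',4'''-pentahydroxy-4'-methoxy-3,3''-biflavanone | COc1ccc([C@H]2Oc3cc(O)cc(O)c3C(=O)[C@@H]2[C@@H]2C(=O)c3c(O)cc(O)cc3O[C@H]2c2ccc(O)cc2)cc1 | intermediate
17 | (2S,3R,2''R,3''S)-5,7,5'',7'',4'''-pentahydroxy-4'-methoxy-3,3''-biflavanone (CNP0196568.3) | COc1ccc([C@H]2Oc3cc(O)cc(O)c3C(=O)[C@@H]2[C@@H]2C(=O)c3c(O)cc(O)cc3O[C@H]2c2ccc(O)cc2)cc1 | target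

Total step count: 8. Longest linear sequence: 6 steps (1, 2, 3, 6, 7, 8); steps 4 and 5 form the second branch.

Steps most likely to fail

1. Step 6 (key step). The aryl anion may be protonated before it acylates, so that only O-arylation occurs. The ortho-acyl phenoxide may capture a second aryne before it closes. The second insertion may stall on a poorly soluble caesium carboxylate. The relation between the two rings C may also equilibrate away from the wanted diastereomer. The fallback uses known chemistry, sets out from 7 and returns at 16. Diacid 7 is coupled with MeNHOMe·HCl (EDC·HCl, HOBt, iPr2NEt; a cyclic anhydride that may form first is opened by the amine and the second acid is coupled in the same way) to the bis(N-methoxy-N-methylamide) F1. 1,3,5-Tris(methoxymethoxy)benzene F2, made from phloroglucinol with MOMCl and iPr2NEt, is lithiated between two acetal oxygens with n-BuLi to 2,4,6-tris(methoxymethoxy)phenyllithium F3. F3 acylates twice on F1 (Weinreb ketone synthesis) to give the bis(aryl ketone) F4. HCl in MeOH removes the six methoxymethyl groups and the 4-methoxybenzyl group to give the bis(2',4',6'-trihydroxychalcone) F5. NaOAc in EtOH then closes both rings C by the usual 2'-hydroxychalcone to flavanone isomerisation, and after the same separation of the trans,trans diastereomers the material is 16.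

2. Step 8. Chiral recognition may be too weak, because the enantiomers differ only in which remote ring B carries the methyl group. The fallback sets out from 15 and returns at 17; it is the reason why the double-primed ring B carries a 4-methoxybenzyl and not a benzyl group. TFA with Et3SiH in CH2Cl2 at 0 °C removes only that group and gives the racemic 4'''-phenol F6. (1S)-Camphanic chloride, Et3N and DMAP convert it into two diastereomeric camphanates, of which the ester of the (2S,3R,2''R,3''S) series F7 is isolated by crystallisation or chromatography on silica. NH3 in MeOH at 0 °C frees the enantiopure phenol F8, and hydrogenolysis over Pd/C as in step 7 gives 17.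

3. Step 7. Ring C may open by hydrogenolysis at the benzylic C2–O1 bond, or the C4 carbonyl may be reduced, while the last of the five benzylic ethers is still being cleaved. The fallback sets out from 15 and returns at 16: BCl3 with pentamethylbenzene in CH2Cl2 at −78 °C removes all five benzylic groups as Friedel–Crafts adducts of the scavenger without any hydrogen, and the non-chelated 4'-methyl ether stays. This fallback makes no new compound (F0).

Further compounds
F1 | step 6 | (2E,3E)-N1,N4-dimethoxy-N1,N4-dimethyl-2-(4-methoxybenzylidene)-3-{4-[(4-methoxybenzyl)oxy]benzylidene}succinamide | COc1ccc(/C=C(C(=O)N(C)OC)\C(=C/c2ccc(OCc3ccc(OC)cc3)cc2)C(=O)N(C)OC)cc1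
F2 | step 6 | 1,3,5-tris(methoxymethoxy)benzene | COCOc1cc(OCOC)cc(OCOC)c1
F3 | step 6 | 2,4,6-tris(methoxymethoxy)phenyllithium | [Li]c1c(OCOC)cc(OCOC)cc1OCOC
F4 | step 6 | (2E,3E)-2-(4-methoxybenzylidene)-3-{4-[(4-methoxybenzyl)oxy]benzylidene}-1,4-bis[2,4,6-tris(methoxymethoxy)phenyl]butane-1,4-dione | COc1ccc(/C=C(C(=O)c2c(OCOC)cc(OCOC)cc2OCOC)\C(=C/c2ccc(OCc3ccc(OC)cc3)cc2)C(=O)c2c(OCOC)cc(OCOC)cc2OCOC)cc1
F5 | step 6 | (2E,3E)-2-(4-hydroxybenzylidene)-3-(4-methoxybenzylidene)-1,4-bis(2,4,6-trihydroxyphenyl)butane-1,4-dione | COc1ccc(/C=C(C(=O)c2c(O)cc(O)cc2O)\C(=C/c2ccc(O)cc2)C(=O)c2c(O)cc(O)cc2O)cc1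
F6 | step 8 | racemic (2S*,3R*,2''R*,3''S*)-5,7,5'',7''-tetrakis(benzyloxy)-4'''-hydroxy-4'-methoxy-3,3''-biflavanone | COc1ccc([C@H]2Oc3cc(OCc4ccccc4)cc(OCc4ccccc4)c3C(=O)[C@@H]2[C@@H]2C(=O)c3c(OCc4ccccc4)cc(OCc4ccccc4)cc3O[C@H]2c2ccc(O)cc2)cc1
F7 | step 8 | (2S,3R,2''R,3''S)-5,7,5'',7''-tetrakis(benzyloxy)-4'-methoxy-3,3''-biflavanon-4'''-yl (1S,4R)-camphanate | COc1ccc([C@H]2Oc3cc(OCc4ccccc4)cc(OCc4ccccc4)c3C(=O)[C@@H]2[C@@H]2C(=O)c3c(OCc4ccccc4)cc(OCc4ccccc4)cc3O[C@H]2c2ccc(OC(=O)[C@]34OC(=O)[C@](C)(CC3)C4(C)C)cc2)cc1
F8 | step 8 | (2S,3R,2''R,3''S)-5,7,5'',7''-tetrakis(benzyloxy)-4'''-hydroxy-4'-methoxy-3,3''-biflavanone | COc1ccc([C@H]2Oc3cc(OCc4ccccc4)cc(OCc4ccccc4)c3C(=O)[C@@H]2[C@@H]2C(=O)c3c(OCc4ccccc4)cc(OCc4ccccc4)cc3O[C@H]2c2ccc(O)cc2)cc1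
F0 | step 7 | none | none
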